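What order do five flasks take by their complex with three exchanged at 5.0 d, and how much do the first and the last hold?

| flask | starting complex | incoming ligand | leaving ligand | remark | time |
|---|---|---|---|---|---|
| zeta | 20 mM | 28 mM | 20 mM | run made earlier |  |
| alpha | 20 mM | 47 mM | 20 mM | run made earlier |  |
| beta | 20 mM | 76 mM | 20 mM | run made earlier |  |
| gamma | 20 mM | 24 mM | 22 mM | run made earlier |  |
| teal | 6.0 mM | 24.0 mM | 20.0 mM |  | 5.0 d |
| grey | 20 mM | 80.0 mM | 30.0 mM |  | 5.0 d |
| violet | 6.0 mM | 100 mM | 30.0 mM |  | 5.0 d |
| green | 80 mM | 100 mM | 20.0 mM |  | 5.0 d |
| red | 20 mM | 24.0 mM | 20.0 mM |  | 5.0 d |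

- zeta (time / d: complex with three exchanged / %, starting complex / %): 0.625: 3, 20; 1.25: 6, 12; 2.08: 3, 11; 2.50: 0, 6
- alpha (time / d: complex with three exchanged / %, starting complex / %): 0.625: 8, 4; 1.25: 6, 6; 2.08: 7, 3; 2.50: 9, 8
- beta (time / d: complex with three exchanged / %, starting complex / %): 0.625: 19, 3; 1.25: 25, 2; 2.08: 22, 0; 2.50: 22, 1
- gamma (time / d: complex with three exchanged / %, starting complex / %): 0.208: 2, 41; 0.500: 0, 24; 1.04: 3, 15; 2.50: 2, 9

(readings scatter by 2 percentage points)



- ranking by amount of complex with three exchanged, in percent of the starting complex charged, from high to low, at 5.0 d (teal / grey / violet / green / red)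
- the amount of complex with three exchanged, in percent of the starting complex charged of the flask you put first, at 5.0 d
- the amount of complex with three exchanged, in percent of the starting complex charged of the flask you put last, at 5.0 d

The beta run looked contradictory. Its 76 mM of incoming ligand on 20 mM of starting complex made 3.80 equivalents, more than the 3 a full exchange takes, and starting complex read 1 % at 2.50 d. Yet complex with three exchanged read 25 % at 1.25 d and 22 % at 2.50 d, level within the scatter.

I counted what was left, not what was made. I assumed exchange one ligand at a time, each step freeing one leaving ligand, and took the beta plateau for an equilibrium (thermodynamic control). Let y be free incoming over free leaving ligand. Setting starting complex aside, I let the complexes with one, two and three exchanged stand as 1 : z : z·z, with z = κy and the same step constant κ assumed for both later steps. The fraction short of the last exchange is then u = (1 + z)/(1 + z + z·z), and the mean number of exchanges is n = (1 + 2z + 3z·z)/(1 + z + z·z).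

The beta readings averaged 22.0 %, so u was 78.0 %, z 0.691 and n 1.76. That left 40.8 mM of incoming ligand against 55.2 mM of leaving ligand: no shortage, but y = 0.740. The step constant κ, read from these readings, was 0.933.

For violet, counting two exchanges per complex gave y = 2.10, hence n = 2.42, y = 1.92, and a share of complex with three exchanged of 53.5 %. Counting two exchanges in grey and teal gave y = 0.571 and 0.375. Green and red, at 1.25 and 1.20 equivalents, I took at one exchange: y = 0.200 and 0.100. Red's share came to about 0.790 %. I ranked the flasks by my y: violet, grey, teal, green, red, with violet highest and red lowest.

The forecast gave violet > grey > teal > green > red, with 54 % and 1 %, holding that the outcome “depends on the free incoming/leaving ratio”.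

The flasks gave violet > grey > teal > green > red, with 54.1 % in violet and 2.25 % in red.

    starting complex + incoming ligand ⇌ leaving ligand + complex with one exchanged (K = 25.0, k = 0.167 /M/min)
    complex with one exchanged + incoming ligand ⇌ leaving ligand + complex with two exchanged (K = 2.22, k = 0.292 /M/min)
    complex with two exchanged + incoming ligand ⇌ leaving ligand + complex with three exchanged (K = 0.778, k = 0.0557 /M/min)
    2 starting complex → homo dimer (k = 0.0214 /M/min)

In violet, 36.4 % stood as complex with two exchanged at 5.00 d. The free amounts there gave y = 1.91, so κ gave a share of 53.3 %. For the neighbour of violet with 60 mM of incoming ligand, counting two exchanges gave y = 1.14, and κ gave a share of 35.4 %. That flask gave 37.0 %.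

Readings and results stem from a simulated flask with constants of no real substance; noise was put on by code.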